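Before you repeat these flasks, decide to compare them by how far each has gone, not by their clock times.

| flask | J | E | remark | time |
|---|---|---|---|---|
| summer | 0.050 M | 0.47 µM | run made earlier |  |
| dawn | 0.050 M | 0.64 µM | run made earlier |  |
| dusk | 0.050 M | 1.1 µM | run made earlier |  |
| spring | 0.099 M | 0.45 µM | run made earlier |  |
| cedar | 0.050 M | 0.45 µM |  | 5.0 min |
| ash | 0.15 M | 1.0 µM |  | 1.5 min |

- summer (time / min: D / %): 0.417: 64.0; 1.33: 84.5; 2.50: 89.3; 4.00: 91.8; 5.00: 92.4
- dawn (time / min: D / %): 0.417: 72.3; 1.33: 88.3; 2.50: 92.4; 4.00: 93.6; 5.00: 94.8
- dusk (time / min: D / %): 1.00: 91.5; 2.00: 94.6; 3.00: 95.8; 4.00: 96.8; 5.00: 96.4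
- spring (time / min: D / %): 1.00: 83.0; 2.00: 87.5; 3.00: 89.8; 4.00: 90.5; 5.00: 90.4

(scatter of a reading: 0.3 percentage points)

* which one finishes higher in amount of D, in percent of the J charged ("neither" within 2 percentage points) (cedar / ash / neither)
* amount of D at the end, in percent of the J charged, cedar
* amount of D at the end, in percent of the J charged, ash

In the summer run, doubling the time from 2.50 min to 5.00 min adds 3.1 percentage points of D. I read this as the J still there at the end, assuming J left falls inversely with time. Call N the turnover count, proportional to charged J times E times time, with the share of J left equal to the inverse of one plus N; read from those two scattered readings, summer stands at N = 31.3. Scaled to dawn, N leaves 2.30%, and dawn's own doubling adds 2.4 points.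

Cedar gets N = 29.9, leaving 3.23%, and ash gets 59.9, leaving 1.64%.

One number is not enough: spring's N of 59.3 is higher than summer's, yet spring ends lower, at 90.4% against 92.4%. So call W the share that is neither J nor D: 4.50% in summer, 7.94% in spring. Scaling W as J over E overshoots spring, at 9.31%, so I take my ash figure of 92.0% as a low end; my cedar figure is 92.1%, and the two lie closer than the margin of 2 points, so my own answer is neither.

The forecast says 92.1% for cedar, 92.3% for ash and neither, holding that “Tripling J probably costs about a point”.

The flasks give 92.2% for cedar and 92.0% for ash, so neither.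

    J + E → D + E, rate k1*[J]^2*[E]/(1 + ([J]/Kh1)^2) (0.0500 M, k = 4.50 × 10⁶ M⁻² s⁻¹)
    2 J → G (k = 0.0380 M⁻¹ s⁻¹)

In cedar, the turning of J into D uses J 13 times as fast as the turning of two J into G at the start, and 27 times as fast at 5.00 min. G stands at 4.64% of the J charged in cedar at 5.00 min, against 6.13% in ash at 1.50 min. The shares of J left that N gave, 3.23% for cedar and 1.64% for ash, stand against 3.2% and 1.8% in those flasks. For the neighbour of cedar charged with 0.20 M of J, N = 120 leaves 0.828% against 0.88%, yet that flask holds 81.5% of D and 17.6% of G.

The earlier runs and the new flask stem from a simulated flask with made-up constants; noise was put on by code.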